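**Plan**

1. Ring locants: C1 = quaternary C(CH3)(vinyl), C2 = CH2, C3 = CH–O-acyl, C4 = CH–C(=CH2)CO2H, C5 = CHOH, C6 = CH–C(=CH2)CH2OH. The enabling feature is the homoallylic alcohol array C5(OH)–C6–C(=CH2)–CH2O of the cyclohexane: C5 can be a formyl carbon and C6 the γ-carbon of a 2-(oxymethyl)allylboronate, the two held 1,6 by the tether C4–C3–C2–C1 with its gem-disubstituted C1.
2. Retrosynthesis, in order: silyl groups off; ring bond C5–C6 (ring-closing allylboration, the boronate made in the same flask from a (Z)-alkenyl iodide and a borylmethylzinc reagent that also supplies the exocyclic =CH2 carbon); ester bond at C3–O (acid fragment C); C3–C4 (carbonyl 2-(alkoxycarbonyl)allylation of aldehyde fragment A with allyl bromide fragment B); C1–alkynyl bond (copper-catalysed SN2' alkynylation).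
3. Forward: the chain is built first (A in 7 steps, B in 3, C in 3; A + B, then C); the only ring closes in the penultimate step and one fluoride treatment ends the route.
4. Stereochemistry: C1 from a chiral NHC–copper catalyst; C3/C4 from a chiral chromium catalyst (face) and a chair transition state (syn); C5/C6 by substrate control in the key step, from the alkene geometry fixed by hydroxyl-directed trans-hydrostannation and from C1, C3 and C4.

Key step: step 18

Remark: for both chiral catalysts the ligand antipode that delivers the drawn configuration is meant, and the ring locants C1–C6 defined above are used for the open-chain intermediates as well.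

**Route**

Step 1
Reactants: 1 tert-butyl(but-3-yn-1-yloxy)dimethylsilane
Product: 4 (2E)-5-{[tert-butyl(dimethyl)silyl]oxy}-3-methylpent-2-en-1-ol, via alkenyldimethylalane 2 (not isolated), via lithium alkenylalanate 3 (not isolated)
Conditions: Me3Al, Cp2ZrCl2 (20 mol%), CH2Cl2, 0 °C → rt; n-BuLi, THF, −78 → 0 °C; (CH2O)n, rt; aq. potassium sodium tartrate
Reagents that add atoms: trimethylaluminium C[Al](C)C; formaldehyde (from paraformaldehyde) C=O
Why: Zirconium-catalysed carboalumination adds methyl and aluminium syn across the terminal alkyne with aluminium on the terminal carbon, and the derived alanate is hydroxymethylated by formaldehyde with retention, so the (E)-trisubstituted allylic alcohol should result (no stereocentre is formed).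

Step 2
Reactants: 4 (2E)-5-{[tert-butyl(dimethyl)silyl]oxy}-3-methylpent-2-en-1-ol
Product: 5 (2E)-5-{[tert-butyl(dimethyl)silyl]oxy}-3-methylpent-2-en-1-yl diethyl phosphate
Conditions: ClP(O)(OEt)2, Et3N, DMAP (cat.), CH2Cl2, 0 °C → rt
Reagents that add atoms: diethyl chlorophosphate CCOP(=O)(Cl)OCC
Why: O-Phosphorylation of the primary allylic alcohol installs the leaving group needed for the copper-catalysed SN2' substitution.

Step 3
Reactants: 5 allylic phosphate; 6 trimethyl(prop-2-yn-1-yloxy)silane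
Product: 9 (4R)-4-(2-{[tert-butyl(dimethyl)silyl]oxy}ethyl)-4-methylhex-5-en-2-yn-1-ol, via alkynyldiisobutylalane 7 (not isolated), via trimethylsilyl ether 8 (not isolated)
Conditions: 6, i-Bu2AlH, Et3N (5 mol%), hexanes/THF, 55 °C; then 5, CuCl2·2H2O (5 mol%), chiral N-aryl-N'-(2-sulfonatoaryl)-4,5-diphenylimidazolinium salt (2.5 mol%), THF, −15 °C; then K2CO3, MeOH, rt
Reagents that add atoms: none
Why: Copper-catalysed enantioselective allylic substitution of the (E)-trisubstituted allylic phosphate with an alkynylaluminium reagent proceeds SN2' and gives the vinyl-bearing all-carbon quaternary centre C1, whose (R) configuration is set by the chiral NHC–copper complex, and the labile O–SiMe3 group is removed by methanolysis in the work-up.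

Step 4
Reactants: 9 (4R)-enynol
Product: 11 (2Z,4R)-4-(2-{[tert-butyl(dimethyl)silyl]oxy}ethyl)-2-iodo-4-methylhexa-2,5-dien-1-ol, via alkenylstannane 10 (not isolated)
Conditions: Bu3SnH, [Cp*RuCl]4 (2.5 mol%), CH2Cl2, rt; then I2, CH2Cl2, 0 °C
Reagents that add atoms: iodine [I][I]
Why: Hydroxyl-directed ruthenium-catalysed trans-hydrostannation places tin on the alkyne carbon next to the carbinol and hydrogen on the distal carbon from opposite faces, and iododestannylation with retention should give the (Z)-2-iodo allylic alcohol in which iodine is cis to the quaternary carbon.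

Step 5
Reactants: 11 (2Z,4R)-iodo dienol
Product: 12 tert-butyl{[(2Z,4R)-4-(2-{[tert-butyl(dimethyl)silyl]oxy}ethyl)-2-iodo-4-methylhexa-2,5-dien-1-yl]oxy}diphenylsilane
Conditions: t-BuPh2SiCl, imidazole, DMF, rt
Reagents that add atoms: tert-butyl(chloro)diphenylsilane CC(C)(C)[Si](Cl)(c1ccccc1)c1ccccc1
Why: Silyl ether formation at the primary allylic alcohol gives an acid-stable, fluoride-labile protecting group that is carried to the last step.

Step 6
Reactants: 12 bis-silyl ether
Product: 13 (3R,4Z)-6-{[tert-butyl(diphenyl)silyl]oxy}-3-ethenyl-5-iodo-3-methylhex-4-en-1-ol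
Conditions: camphorsulfonic acid (10 mol%), MeOH/CH2Cl2 (1:1), 0 °C
Reagents that add atoms: none
Why: Acid-catalysed methanolysis (selective desilylation) cleaves the primary tert-butyldimethylsilyl ether much faster than the tert-butyldiphenylsilyl ether.

Step 7
Reactants: 13 primary alcohol
Product: 14 (3R,4Z)-6-{[tert-butyl(diphenyl)silyl]oxy}-3-ethenyl-5-iodo-3-methylhex-4-enal (fragment A)
Conditions: Dess–Martin periodinane, NaHCO3, CH2Cl2, 0 °C → rt
Reagents that add atoms: none
Why: Dess–Martin oxidation gives the aldehyde under buffered conditions, and the adjacent quaternary centre cannot epimerise.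

Step 8
Reactants: 15 prop-2-enoyl chloride; 16 2-(trimethylsilyl)ethan-1-ol
Product: 17 2-(trimethylsilyl)ethyl prop-2-enoate
Conditions: Et3N, CH2Cl2, 0 °C
Reagents that add atoms: none
Why: Esterification of the alcohol with the acid chloride gives an acrylate whose ester is cleavable by fluoride at the end.

Step 9
Reactants: 17 2-(trimethylsilyl)ethyl prop-2-enoate; 18 {[tert-butyl(dimethyl)silyl]oxy}acetaldehyde
Product: 19 2-(trimethylsilyl)ethyl 4-{[tert-butyl(dimethyl)silyl]oxy}-3-hydroxy-2-methylidenebutanoate (racemic)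
Conditions: DABCO, 1,4-dioxane/H2O, rt
Reagents that add atoms: none
Why: Morita–Baylis–Hillman reaction, in which DABCO adds to the acrylate and the resulting enolate adds to the α-silyloxy aldehyde, gives a racemic allylic alcohol whose stereocentre is removed in the next step.

Step 10
Reactants: 19 Morita–Baylis–Hillman adduct
Product: 20 2-(trimethylsilyl)ethyl (2Z)-2-(bromomethyl)-4-{[tert-butyl(dimethyl)silyl]oxy}but-2-enoate (fragment B)
Conditions: N-bromosuccinimide, Me2S, CH2Cl2, 0 °C → rt
Reagents that add atoms: N-bromosuccinimide O=C1CCC(=O)N1Br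
Why: Bromosulfonium activation of the allylic alcohol and SN2' attack of bromide (allylic transposition) should give the thermodynamically preferred (Z)-2-(bromomethyl)enoate, in which the silyloxymethyl group is trans to the ester.

Step 11
Reactants: 14 fragment A aldehyde; 20 fragment B allyl bromide
Product: 22 2-(trimethylsilyl)ethyl (3S,4R,6R,7Z)-3-({[tert-butyl(dimethyl)silyl]oxy}methyl)-9-{[tert-butyl(diphenyl)silyl]oxy}-6-ethenyl-4-hydroxy-8-iodo-6-methyl-2-methylidenenon-7-enoate, via trimethylsilyl ether 21 (not isolated)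
Conditions: CrCl2 (10 mol%), chiral 3,6-di-tert-butyl-1,8-bis(4-isopropyl-4,5-dihydrooxazol-2-yl)-9H-carbazole (12 mol%), Et3N (20 mol%), Mn powder, Me3SiCl, THF, rt; then aq. citric acid, THF/MeOH, 0 °C
Reagents that add atoms: none
Why: Catalytic asymmetric Nozaki–Hiyama–Kishi-type 2-(alkoxycarbonyl)allylation, in which the allylchromium species adds through a chair transition state with its CH2OSi group cis to the metal-bearing carbon (syn relationship of C3–O and C4–C5), the chiral bis(oxazolinyl)carbazole–chromium complex selects the aldehyde face (C3 R, hence C4 S) because the remote quaternary centre exerts no bias, and Me3SiCl turns the chromium alkoxide over as a silyl ether that cannot lactonise.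

Step 12
Reactants: 23 3-methylfuran-2(5H)-one
Product: 24 (2Z)-2-methylbut-2-ene-1,4-diol
Conditions: i-Bu2AlH (2.5 equiv), CH2Cl2, −78 → 0 °C; aq. potassium sodium tartrate
Reagents that add atoms: none
Why: Hydride reduction of the unsaturated lactone by 1,2-addition (lactone to diol) keeps the ring-derived (Z) geometry of the alkene.

Step 13
Reactants: 24 (2Z)-2-methylbut-2-ene-1,4-diol
Product: 25 (2Z)-4-hydroxy-3-methylbut-2-en-1-yl acetate
Conditions: Candida antarctica lipase B (immobilised), vinyl acetate, THF, rt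
Reagents that add atoms: vinyl acetate C=COC(C)=O
Why: Lipase-catalysed transesterification (a serine hydrolase) should acylate only the less hindered hydroxymethyl group on the CH= carbon, a distinction between two primary allylic alcohols that simple acylating agents do not make.

Step 14
Reactants: 25 (2Z)-4-hydroxy-3-methylbut-2-en-1-yl acetate
Product: 26 (2Z)-4-(acetyloxy)-2-methylbut-2-enoic acid (fragment C)
Conditions: TEMPO (7 mol%), NaClO2, NaOCl (2 mol%), MeCN/phosphate buffer pH 6.7, 35 °C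
Reagents that add atoms: sodium chlorite [Na+].[O-]Cl=O
Why: TEMPO-catalysed oxidation of the primary allylic alcohol to the aldehyde with chlorite oxidation to the acid in the same flask runs near neutral pH, so the (Z) geometry and the acetate should be kept.

Step 15
Reactants: 22 homoallylic alcohol; 26 fragment C acid
Product: 28 2-(trimethylsilyl)ethyl (3S,4R,6R,7Z)-4-{[(2Z)-4-(acetyloxy)-2-methylbut-2-enoyl]oxy}-3-({[tert-butyl(dimethyl)silyl]oxy}methyl)-9-{[tert-butyl(diphenyl)silyl]oxy}-6-ethenyl-8-iodo-6-methyl-2-methylidenenon-7-enoate, via acid chloride 27 (not isolated)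
Conditions: 26, 1-chloro-N,N,2-trimethylprop-1-en-1-amine, CH2Cl2, 0 °C; then 22, pyridine, CH2Cl2, 0 °C → rt
Reagents that add atoms: none
Why: Acid chloride formation with the neutral α-chloroenamine and esterification of the only free hydroxyl (C3–OH) with pyridine avoid the strongly nucleophilic acyl-transfer catalysts that isomerise (Z)-2-methylbut-2-enoates, and capping C3–OH removes the risk of lactonisation onto the acrylate.

Step 16
Reactants: 28 fully protected ester
Product: 29 the C5 primary alcohol: 2-(trimethylsilyl)ethyl (3S,4R,6R,7Z)-4-{[(2Z)-4-(acetyloxy)-2-methylbut-2-enoyl]oxy}-9-{[tert-butyl(diphenyl)silyl]oxy}-6-ethenyl-3-(hydroxymethyl)-8-iodo-6-methyl-2-methylidenenon-7-enoate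
Conditions: HF·pyridine, pyridine, THF, 0 °C
Reagents that add atoms: none
Why: Buffered fluoride-mediated desilylation removes the primary tert-butyldimethylsilyl ether faster than the tert-butyldiphenylsilyl ether and leaves the 2-(trimethylsilyl)ethyl ester, the acetate and the alkenyl iodide untouched.

Step 17
Reactants: 29 C5 primary alcohol
Product: 30 the C5 aldehyde: 2-(trimethylsilyl)ethyl (3R,4R,6R,7Z)-4-{[(2Z)-4-(acetyloxy)-2-methylbut-2-enoyl]oxy}-9-{[tert-butyl(diphenyl)silyl]oxy}-6-ethenyl-3-formyl-8-iodo-6-methyl-2-methylidenenon-7-enoate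
Conditions: Dess–Martin periodinane, NaHCO3, CH2Cl2, 0 °C; used at once
Reagents that add atoms: none
Why: Dess–Martin oxidation under bicarbonate buffer should give the β-acyloxy aldehyde without base-induced elimination or epimerisation at C4 (the C4 descriptor changes only because the CIP priorities change).

Step 18
Reactants: 30 iodo aldehyde
Product: 33 2-(trimethylsilyl)ethyl 2-[(1S,2R,3S,4R,6R)-6-{[(2Z)-4-(acetyloxy)-2-methylbut-2-enoyl]oxy}-3-(3-{[tert-butyl(diphenyl)silyl]oxy}prop-1-en-2-yl)-4-ethenyl-2-hydroxy-4-methylcyclohexyl]prop-2-enoate, via allylboronate 31 (not isolated), via pinacol borate 32 (not isolated)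
Conditions: IZnCH2B(pin) (from ICH2B(pin) and Zn dust, THF), Pd(PPh3)4 (5 mol%), THF, 25 → 45 °C; then aq. NaHCO3, rt
Reagents that add atoms: [(4,4,5,5-tetramethyl-1,3,2-dioxaborolan-2-yl)methyl]zinc iodide CC1(C)OB(C[Zn]I)OC1(C)C
Why: Oxidative addition of zerovalent palladium into the alkenyl C–I bond, transmetalation with the borylmethylzinc reagent and reductive elimination give, with retention of alkene geometry, the 2-(silyloxymethyl)allylboronate 31 whose CH2B group is cis to the C1 tether, and this boronate then transfers its allyl group to the C5 formyl group through a six-membered chair (Zimmerman–Traxler) transition state in which the B–O and C5–C6 bonds form together. The closest known reaction types are the palladium-catalysed coupling of alkenyl iodides with (dialkoxyboryl)methylzinc reagents followed by carbonyl allylboration, and the ring-closing allylboration of ω-oxo allylboronates to 2-alkenylcycloalkanols. The cyclohexane closes in 6-exo-trig mode at the formyl carbon, with the C=O and the C6=C π bonds both outside the new ring, in a cis-fused chair–chair bicyclic transition state. The cis relationship of C5–OH and the C6 alkenyl group follows from the allyl geometry, which forces the C1 tether axial in the boron-containing chair, and the facial sense relative to C1, C3 and C4 follows from the forming cyclohexane chair that keeps the C3 acyloxy group equatorial, since attack on the other face would need vinyl, C3–O and C5–O to be syn-axial. The step needs oxidative addition at C–I in preference to the allylic acetate, which the much faster reaction of the alkenyl iodide should secure, and a stereospecific closed transition state, which the configurationally stable pinacol boronate secures because it reacts only with the aldehyde, while the non-basic medium protects the epimerisable C4 centre.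

Step 19
Reactants: 33 protected cyclohexanol
Product: 34 2-[(1S,2R,3S,4R,6R)-6-{[(2Z)-4-(acetyloxy)-2-methylbut-2-enoyl]oxy}-4-ethenyl-2-hydroxy-3-(3-hydroxyprop-1-en-2-yl)-4-methylcyclohexyl]prop-2-enoic acid (target)
Conditions: tris(dimethylamino)sulfonium difluorotrimethylsilicate, DMF, 0 °C → rt; aq. NH4Cl, 0 °C
Reagents that add atoms: none
Why: Fluoride-induced global deprotection cleaves the silyl ether and fragments the 2-(trimethylsilyl)ethyl ester to the carboxylate, ethene and Me3SiF, so the acid is released under non-acidic conditions and the γ-hydroxy acid, whose hydroxyl and carboxyl-bearing groups are trans-diaxial in the chair with C3–O equatorial, should not lactonise.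

**Compound list**

1 | tert-butyl(but-3-yn-1-yloxy)dimethylsilane | C#CCCO[Si](C)(C)C(C)(C)C | starting material
2 | [(1E)-4-{[tert-butyl(dimethyl)silyl]oxy}-2-methylbut-1-en-1-yl]dimethylalane | C[Al](C)/C=C(\C)CCO[Si](C)(C)C(C)(C)C | intermediate
3 | lithium butyl[(1E)-4-{[tert-butyl(dimethyl)silyl]oxy}-2-methylbut-1-en-1-yl]dimethylaluminate | [Li+].CCCC[Al-](C)(C)/C=C(\C)CCO[Si](C)(C)C(C)(C)C | intermediate
4 | (2E)-5-{[tert-butyl(dimethyl)silyl]oxy}-3-methylpent-2-en-1-ol | OC/C=C(\C)CCO[Si](C)(C)C(C)(C)C | intermediate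
5 | (2E)-5-{[tert-butyl(dimethyl)silyl]oxy}-3-methylpent-2-en-1-yl diethyl phosphate | CCOP(=O)(OCC)OC/C=C(\C)CCO[Si](C)(C)C(C)(C)C | intermediate
6 | trimethyl(prop-2-yn-1-yloxy)silane | C#CCO[Si](C)(C)C | starting material
7 | bis(2-methylpropyl){3-[(trimethylsilyl)oxy]prop-1-yn-1-yl}alane | CC(C)C[Al](CC(C)C)C#CCO[Si](C)(C)C | intermediate
8 | tert-butyl{[(3R)-3-ethenyl-3-methyl-6-[(trimethylsilyl)oxy]hex-4-yn-1-yl]oxy}dimethylsilane | C=C[C@@](C)(CCO[Si](C)(C)C(C)(C)C)C#CCO[Si](C)(C)C | intermediate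
9 | (4R)-4-(2-{[tert-butyl(dimethyl)silyl]oxy}ethyl)-4-methylhex-5-en-2-yn-1-ol | C=C[C@@](C)(CCO[Si](C)(C)C(C)(C)C)C#CCO | intermediate
10 | (2Z,4R)-4-(2-{[tert-butyl(dimethyl)silyl]oxy}ethyl)-4-methyl-2-(tributylstannyl)hexa-2,5-dien-1-ol | C=C[C@@](C)(CCO[Si](C)(C)C(C)(C)C)/C=C(/CO)[Sn](CCCC)(CCCC)CCCC | intermediate
11 | (2Z,4R)-4-(2-{[tert-butyl(dimethyl)silyl]oxy}ethyl)-2-iodo-4-methylhexa-2,5-dien-1-ol | C=C[C@@](C)(CCO[Si](C)(C)C(C)(C)C)/C=C(\I)CO | intermediate
12 | tert-butyl{[(2Z,4R)-4-(2-{[tert-butyl(dimethyl)silyl]oxy}ethyl)-2-iodo-4-methylhexa-2,5-dien-1-yl]oxy}diphenylsilane | C=C[C@@](C)(CCO[Si](C)(C)C(C)(C)C)/C=C(\I)CO[Si](c1ccccc1)(c1ccccc1)C(C)(C)C | intermediate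
13 | (3R,4Z)-6-{[tert-butyl(diphenyl)silyl]oxy}-3-ethenyl-5-iodo-3-methylhex-4-en-1-ol | C=C[C@@](C)(CCO)/C=C(\I)CO[Si](c1ccccc1)(c1ccccc1)C(C)(C)C | intermediate
14 | (3R,4Z)-6-{[tert-butyl(diphenyl)silyl]oxy}-3-ethenyl-5-iodo-3-methylhex-4-enal (fragment A) | C=C[C@@](C)(CC=O)/C=C(\I)CO[Si](c1ccccc1)(c1ccccc1)C(C)(C)C | intermediate
15 | prop-2-enoyl chloride | C=CC(Cl)=O | starting material
16 | 2-(trimethylsilyl)ethan-1-ol | C[Si](C)(C)CCO | starting material
17 | 2-(trimethylsilyl)ethyl prop-2-enoate | C=CC(=O)OCC[Si](C)(C)C | intermediate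
18 | {[tert-butyl(dimethyl)silyl]oxy}acetaldehyde | O=CCO[Si](C)(C)C(C)(C)C | starting material
19 | 2-(trimethylsilyl)ethyl 4-{[tert-butyl(dimethyl)silyl]oxy}-3-hydroxy-2-methylidenebutanoate (racemic) | C=C(C(=O)OCC[Si](C)(C)C)C(O)CO[Si](C)(C)C(C)(C)C | intermediate
20 | 2-(trimethylsilyl)ethyl (2Z)-2-(bromomethyl)-4-{[tert-butyl(dimethyl)silyl]oxy}but-2-enoate (fragment B) | C[Si](C)(C)CCOC(=O)/C(CBr)=C/CO[Si](C)(C)C(C)(C)C | intermediate
21 | 2-(trimethylsilyl)ethyl (3S,4R,6R,7Z)-3-({[tert-butyl(dimethyl)silyl]oxy}methyl)-9-{[tert-butyl(diphenyl)silyl]oxy}-6-ethenyl-8-iodo-6-methyl-2-methylidene-4-[(trimethylsilyl)oxy]non-7-enoate | C=C[C@@](C)(C[C@@H](O[Si](C)(C)C)[C@@H](C(=C)C(=O)OCC[Si](C)(C)C)CO[Si](C)(C)C(C)(C)C)/C=C(\I)CO[Si](c1ccccc1)(c1ccccc1)C(C)(C)C | intermediate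
22 | 2-(trimethylsilyl)ethyl (3S,4R,6R,7Z)-3-({[tert-butyl(dimethyl)silyl]oxy}methyl)-9-{[tert-butyl(diphenyl)silyl]oxy}-6-ethenyl-4-hydroxy-8-iodo-6-methyl-2-methylidenenon-7-enoate | C=C[C@@](C)(C[C@@H](O)[C@@H](C(=C)C(=O)OCC[Si](C)(C)C)CO[Si](C)(C)C(C)(C)C)/C=C(\I)CO[Si](c1ccccc1)(c1ccccc1)C(C)(C)C | intermediate
23 | 3-methylfuran-2(5H)-one | CC1=CCOC1=O | starting material
24 | (2Z)-2-methylbut-2-ene-1,4-diol | OC/C(C)=C\CO | intermediate
25 | (2Z)-4-hydroxy-3-methylbut-2-en-1-yl acetate | CC(=O)OC/C=C(/C)CO | intermediate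
26 | (2Z)-4-(acetyloxy)-2-methylbut-2-enoic acid (fragment C) | CC(=O)OC/C=C(/C)C(=O)O | intermediate
27 | (2Z)-4-(acetyloxy)-2-methylbut-2-enoyl chloride | CC(=O)OC/C=C(/C)C(Cl)=O | intermediate
28 | 2-(trimethylsilyl)ethyl (3S,4R,6R,7Z)-4-{[(2Z)-4-(acetyloxy)-2-methylbut-2-enoyl]oxy}-3-({[tert-butyl(dimethyl)silyl]oxy}methyl)-9-{[tert-butyl(diphenyl)silyl]oxy}-6-ethenyl-8-iodo-6-methyl-2-methylidenenon-7-enoate | C=C[C@@](C)(C[C@@H](OC(=O)/C(C)=C\COC(C)=O)[C@@H](C(=C)C(=O)OCC[Si](C)(C)C)CO[Si](C)(C)C(C)(C)C)/C=C(\I)CO[Si](c1ccccc1)(c1ccccc1)C(C)(C)C | intermediate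
29 | 2-(trimethylsilyl)ethyl (3S,4R,6R,7Z)-4-{[(2Z)-4-(acetyloxy)-2-methylbut-2-enoyl]oxy}-9-{[tert-butyl(diphenyl)silyl]oxy}-6-ethenyl-3-(hydroxymethyl)-8-iodo-6-methyl-2-methylidenenon-7-enoate | C=C[C@@](C)(C[C@@H](OC(=O)/C(C)=C\COC(C)=O)[C@@H](C(=C)C(=O)OCC[Si](C)(C)C)CO)/C=C(\I)CO[Si](c1ccccc1)(c1ccccc1)C(C)(C)C | intermediate
30 | 2-(trimethylsilyl)ethyl (3R,4R,6R,7Z)-4-{[(2Z)-4-(acetyloxy)-2-methylbut-2-enoyl]oxy}-9-{[tert-butyl(diphenyl)silyl]oxy}-6-ethenyl-3-formyl-8-iodo-6-methyl-2-methylidenenon-7-enoate | C=C[C@@](C)(C[C@@H](OC(=O)/C(C)=C\COC(C)=O)[C@@H](C(=C)C(=O)OCC[Si](C)(C)C)C=O)/C=C(\I)CO[Si](c1ccccc1)(c1ccccc1)C(C)(C)C | intermediate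
31 | 2-(trimethylsilyl)ethyl (3R,4R,6R,7E)-4-{[(2Z)-4-(acetyloxy)-2-methylbut-2-enoyl]oxy}-9-{[tert-butyl(diphenyl)silyl]oxy}-6-ethenyl-3-formyl-6-methyl-2-methylidene-8-[(4,4,5,5-tetramethyl-1,3,2-dioxaborolan-2-yl)methyl]non-7-enoate (CH2B cis to C1) | C=C[C@@](C)(C[C@@H](OC(=O)/C(C)=C\COC(C)=O)[C@@H](C(=C)C(=O)OCC[Si](C)(C)C)C=O)/C=C(\CB1OC(C)(C)C(C)(C)O1)CO[Si](c1ccccc1)(c1ccccc1)C(C)(C)C | intermediate
32 | 2-(trimethylsilyl)ethyl 2-[(1S,2R,3S,4R,6R)-6-{[(2Z)-4-(acetyloxy)-2-methylbut-2-enoyl]oxy}-3-(3-{[tert-butyl(diphenyl)silyl]oxy}prop-1-en-2-yl)-4-ethenyl-4-methyl-2-[(4,4,5,5-tetramethyl-1,3,2-dioxaborolan-2-yl)oxy]cyclohexyl]prop-2-enoate | C=C[C@@]1(C)C[C@@H](OC(=O)/C(C)=C\COC(C)=O)[C@@H](C(=C)C(=O)OCC[Si](C)(C)C)[C@H](OB2OC(C)(C)C(C)(C)O2)[C@@H]1C(=C)CO[Si](c1ccccc1)(c1ccccc1)C(C)(C)C | intermediate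
33 | 2-(trimethylsilyl)ethyl 2-[(1S,2R,3S,4R,6R)-6-{[(2Z)-4-(acetyloxy)-2-methylbut-2-enoyl]oxy}-3-(3-{[tert-butyl(diphenyl)silyl]oxy}prop-1-en-2-yl)-4-ethenyl-2-hydroxy-4-methylcyclohexyl]prop-2-enoate | C=C[C@@]1(C)C[C@@H](OC(=O)/C(C)=C\COC(C)=O)[C@@H](C(=C)C(=O)OCC[Si](C)(C)C)[C@H](O)[C@@H]1C(=C)CO[Si](c1ccccc1)(c1ccccc1)C(C)(C)C | intermediate
34 | 2-[(1S,2R,3S,4R,6R)-6-{[(2Z)-4-(acetyloxy)-2-methylbut-2-enoyl]oxy}-4-ethenyl-2-hydroxy-3-(3-hydroxyprop-1-en-2-yl)-4-methylcyclohexyl]prop-2-enoic acid | C=C[C@@]1(C)C[C@@H](OC(=O)/C(C)=C\COC(C)=O)[C@@H](C(=C)C(=O)O)[C@H](O)[C@@H]1C(=C)CO | target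

**Count and risks**

Total step count: 19. Longest linear sequence: 13 steps (steps 1–7, 11, 15–19).

Steps most likely to fail:

Step 18. Zerovalent palladium may ionise the allylic acetate of the side chain. The β-acyloxy aldehyde may eliminate or epimerise at C4 before the boronate is in place. The chair preference may also erode, because the productive chair carries a syn-axial CH3/O–B contact and a boat alternative would lead to the trans isomer. The fallback sets out from 22 and comes back to the route at 33. It moves the palladium step ahead of both the acetate and the aldehyde. Negishi coupling of 22 with IZnCH2B(pin) and Pd(PPh3)4 should give the allylboronate alcohol F1. Acylation with acid chloride 27 and pyridine gives the allylboronate ester F2. Buffered HF·pyridine gives the primary alcohol F3. Dess–Martin oxidation of F3 then liberates aldehyde 31 in a palladium-free, non-basic medium, where it closes through 32 to 33 (oxidation-triggered ring-closing allylboration).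

Step 11. Facial control by the chromium catalyst may be incomplete on an aldehyde that has no bias of its own. The allylchromium may lose silyloxide by β-elimination, and the chromium alkoxide may lactonise onto the ester. The fallback sets out from 20 and comes back at 22. Pd2(dba)3-catalysed borylation of 20 with B2pin2 should give the allylboronate F4, with CH2B cis to CH2OSi. Allylboration of 14 with F4, catalysed by a chiral 3,3'-bis(2,4,6-triisopropylphenyl)-1,1'-binaphthyl-2,2'-diyl hydrogen phosphate, passes through the same chair and gives the O-boryl adduct F5, which is hydrolysed to 22. A boronate cannot β-eliminate and the borate cannot lactonise.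

Step 15. The 4-acetoxy-2-methylbut-2-enoyl unit may isomerise from Z to E during acyl transfer, and slow acylation of the hindered carbinol gives the γ-hydroxy ester time to lactonise. The fallback sets out from 22 and comes back at 28. Esterification of 22 with 2-[bis(2,2,2-trifluoroethoxy)phosphoryl]propanoic acid (dicyclohexylcarbodiimide, DMAP cat.) gives the phosphonate ester F6. Still–Gennari olefination of F6 with acetoxyacetaldehyde (KN(SiMe3)2, 18-crown-6, THF, −78 °C) builds the (Z)-alkene on the substrate and gives 28.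

Further compounds
F1 | step 18 | allylboronate alcohol: 22 with iodine replaced by CH2B(pin) | C=C[C@@](C)(C[C@@H](O)[C@@H](C(=C)C(=O)OCC[Si](C)(C)C)CO[Si](C)(C)C(C)(C)C)/C=C(\CB1OC(C)(C)C(C)(C)O1)CO[Si](c1ccccc1)(c1ccccc1)C(C)(C)C
F2 | step 18 | allylboronate ester: F1 acylated at C3–O with the (2Z)-4-(acetyloxy)-2-methylbut-2-enoyl group | C=C[C@@](C)(C[C@@H](OC(=O)/C(C)=C\COC(C)=O)[C@@H](C(=C)C(=O)OCC[Si](C)(C)C)CO[Si](C)(C)C(C)(C)C)/C=C(\CB1OC(C)(C)C(C)(C)O1)CO[Si](c1ccccc1)(c1ccccc1)C(C)(C)C
F3 | step 18 | primary alcohol: F2 without the tert-butyldimethylsilyl group | C=C[C@@](C)(C[C@@H](OC(=O)/C(C)=C\COC(C)=O)[C@@H](C(=C)C(=O)OCC[Si](C)(C)C)CO)/C=C(\CB1OC(C)(C)C(C)(C)O1)CO[Si](c1ccccc1)(c1ccccc1)C(C)(C)C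
F4 | step 11 | 2-(trimethylsilyl)ethyl (2E)-4-{[tert-butyl(dimethyl)silyl]oxy}-2-[(4,4,5,5-tetramethyl-1,3,2-dioxaborolan-2-yl)methyl]but-2-enoate | C[Si](C)(C)CCOC(=O)/C(CB1OC(C)(C)C(C)(C)O1)=C/CO[Si](C)(C)C(C)(C)C
F5 | step 11 | O-boryl adduct: pinacol borate of 22 at C3–O | C=C[C@@](C)(C[C@@H](OB1OC(C)(C)C(C)(C)O1)[C@@H](C(=C)C(=O)OCC[Si](C)(C)C)CO[Si](C)(C)C(C)(C)C)/C=C(\I)CO[Si](c1ccccc1)(c1ccccc1)C(C)(C)C
F6 | step 15 | phosphonate ester: 22 esterified at C3–O with 2-[bis(2,2,2-trifluoroethoxy)phosphoryl]propanoic acid (epimers at the phosphonate carbon) | C=C[C@@](C)(C[C@@H](OC(=O)C(C)P(=O)(OCC(F)(F)F)OCC(F)(F)F)[C@@H](C(=C)C(=O)OCC[Si](C)(C)C)CO[Si](C)(C)C(C)(C)C)/C=C(\I)CO[Si](c1ccccc1)(c1ccccc1)C(C)(C)C
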